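**Plan**
- The heptane chain is numbered C1–C7 between the aryl rings (acetate on C3, hydroxyl on C5). Benzylic C1 lies four carbons from the C5 oxygen, so C1–C5 and that oxygen can be folded into a 2-aryloxane with the acetate on ring carbon 4 (= C3).
- Retrosynthesis: C1–H goes back to a C1–O5 ring bond (hydrogenolysis). The oxane is then cut at C1–O5, C1–C2 and C3–OAc (Prins) into O-benzylvanillin, acetic acid and the (S)-homoallylic alcohol C2–C7, which is cut at C4–C5 (allylation) to a 3-arylpropanal.
- Forward: O-benzylation and oxidation of dihydroconiferyl alcohol, asymmetric allylation, Prins closure of the only ring, then one hydrogenolysis that opens the ring and frees both phenols.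
- Stereochemistry: C5 (S) comes from reagent-controlled Brown allylboration; C3 (S) is set relative to C5 in the chair Prins transition state; the temporary centre C1 is erased at the end.
- The diol core is C2-symmetric, so the monoacetate is one compound whichever oxygen carries the acetyl group, and acetyl migration would be degenerate.

Key step: step 4

Remark: (+)-Ipc2BOMe is (+)-B-methoxydiisopinocampheylborane, the reagent made from (−)-α-pinene; it and compounds 1, 2, 7 and 8 are taken as purchased.

Step 1
Reactants: 1 4-(3-hydroxypropyl)-2-methoxyphenol (dihydroconiferyl alcohol); 2 benzyl bromide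
Product: 3 3-[4-(benzyloxy)-3-methoxyphenyl]propan-1-ol
Conditions: K2CO3, acetone, reflux
Reagents that add atoms: none
Why: Williamson ether synthesis, in which K2CO3 deprotonates only the phenol (the primary alcohol is far less acidic) and the phenoxide displaces bromide from 2 in an SN2 reaction.

Step 2
Reactants: 3 3-[4-(benzyloxy)-3-methoxyphenyl]propan-1-ol
Product: 4 3-[4-(benzyloxy)-3-methoxyphenyl]propanal
Conditions: TEMPO (cat.), PhI(OAc)2, CH2Cl2, rt
Reagents that add atoms: none
Why: Oxoammonium-mediated alcohol oxidation (TEMPO/PhI(OAc)2), which under anhydrous conditions should stop at the aldehyde and leave the benzyl ether and the electron-rich arene untouched.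

Step 3
Reactants: 4 3-[4-(benzyloxy)-3-methoxyphenyl]propanal
Product: 6 (3S)-1-[4-(benzyloxy)-3-methoxyphenyl]hex-5-en-3-ol, via borinate ester 5 (not isolated)
Conditions: (+)-Ipc2BOMe, allylMgBr, Et2O, 0 °C → rt, Mg salts filtered off; then 4, Et2O, −100 °C; then NaOH, H2O2, 0 °C → rt
Reagents that add atoms: allylmagnesium bromide, C=CC[Mg]Br (allyl group, passed on through (+)-B-allyldiisopinocampheylborane, C=CCB([C@H]1C[C@H]2C[C@H](C2(C)C)[C@@H]1C)[C@H]1C[C@H]2C[C@H](C2(C)C)[C@@H]1C)
Why: Brown asymmetric allylboration, in which the allylborane from (−)-α-pinene should deliver allyl to the Re face of the aldehyde through a chair Zimmerman–Traxler transition state with the aldehyde chain equatorial, setting C5 as S, after which oxidative work-up cleaves borinate 5.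

Step 4
Reactants: 6 (3S)-1-[4-(benzyloxy)-3-methoxyphenyl]hex-5-en-3-ol; 7 4-(benzyloxy)-3-methoxybenzaldehyde (O-benzylvanillin); 8 acetic acid
Product: 11 (2S,4R,6S)-2-[4-(benzyloxy)-3-methoxyphenyl]-6-{2-[4-(benzyloxy)-3-methoxyphenyl]ethyl}oxan-4-yl acetate, via E-oxocarbenium ion 9 (not isolated), via oxan-4-yl cation 10 (not isolated)
Conditions: BF3·OEt2 (2 equiv), 8 (excess), TMSOAc, cyclohexane–CH2Cl2, 0 °C → rt
Reagents that add atoms: none
Why: BF3·OEt2 condenses 7 with the C5 hydroxyl of 6 to the aryl-conjugated E-oxocarbenium ion 9, the terminal alkene carbon C2 attacks C1 through a chair transition state to give the oxan-4-yl cation 10, and acetate from 8 caps C3. The closest known reaction type is the three-component Prins cyclisation of a homoallylic alcohol, an aldehyde and a carboxylic acid to a 2,4,6-cis 4-acyloxyoxane. The one ring, the oxane made of O5 and C1–C5, closes in the 6-endo-trig mode, both alkene carbons ending up inside the ring. C1 is set by the chair in which the aryl group on the E-oxocarbenium carbon and the arylethyl chain on C5 are both equatorial, and C3 by equatorial capture of cation 10, both relative to the S centre at C5 brought in by 6; the all-cis (2S,4R,6S) ring corresponds to the anti C3/C5 relationship of the target. The step needs C5 to keep its configuration and the two side chains not to be exchanged: the electron-rich aryl group makes 9 far more stable than its 2-oxonia-Cope isomer, so the equilibrium stays on the side of 9 and the C5–O bond is not ionised. Capture by acetate instead of fluoride is secured by the excess of 8 together with TMSOAc as fluoride trap, and the low temperature should keep the aryl benzyl ethers intact.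

Step 5
Reactants: 11 (2S,4R,6S)-2-[4-(benzyloxy)-3-methoxyphenyl]-6-{2-[4-(benzyloxy)-3-methoxyphenyl]ethyl}oxan-4-yl acetate
Product: 13 (3S,5S)-5-hydroxy-1,7-bis(4-hydroxy-3-methoxyphenyl)heptan-3-yl acetate, via bisphenol oxane 12 (not isolated)
Conditions: H2 (3 bar), Pd(OH)2 on carbon, EtOAc–AcOH, rt
Reagents that add atoms: none
Why: Catalytic hydrogenolysis, which should first remove both O-benzyl groups (12) and then, helped by acetic acid and the para-hydroxy aryl group, cut the benzylic C1–O ring bond so that C1 becomes a methylene group and the C5 hydroxyl is freed, while the non-benzylic C3 acetate and both stereocentres are not touched.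

**Compound list**
1 | 4-(3-hydroxypropyl)-2-methoxyphenol (dihydroconiferyl alcohol) | COc1cc(CCCO)ccc1O | starting material
2 | benzyl bromide | BrCc1ccccc1 | starting material
3 | 3-[4-(benzyloxy)-3-methoxyphenyl]propan-1-ol | COc1cc(CCCO)ccc1OCc1ccccc1 | intermediate
4 | 3-[4-(benzyloxy)-3-methoxyphenyl]propanal | COc1cc(CCC=O)ccc1OCc1ccccc1 | intermediate
5 | (3S)-1-[4-(benzyloxy)-3-methoxyphenyl]hex-5-en-3-yl diisopinocampheylborinate (formed in the flask, not isolated) | C=CC[C@H](CCc1ccc(OCc2ccccc2)c(OC)c1)OB([C@H]3C[C@H]4C[C@H](C4(C)C)[C@@H]3C)[C@H]3C[C@H]4C[C@H](C4(C)C)[C@@H]3C | intermediate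
6 | (3S)-1-[4-(benzyloxy)-3-methoxyphenyl]hex-5-en-3-ol | C=CC[C@H](CCc1ccc(OCc2ccccc2)c(OC)c1)O | intermediate
7 | 4-(benzyloxy)-3-methoxybenzaldehyde (O-benzylvanillin) | COc1cc(C=O)ccc1OCc1ccccc1 | starting material
8 | acetic acid | CC(=O)O | starting material
9 | (E)-{[4-(benzyloxy)-3-methoxyphenyl]methylidene}{(3S)-1-[4-(benzyloxy)-3-methoxyphenyl]hex-5-en-3-yl}oxonium (formed in the flask, not isolated) | C=CC[C@H](CCc1ccc(OCc2ccccc2)c(OC)c1)/[O+]=C/c1ccc(OCc2ccccc2)c(OC)c1 | intermediate
10 | 2,6-cis-2-[4-(benzyloxy)-3-methoxyphenyl]-6-{2-[4-(benzyloxy)-3-methoxyphenyl]ethyl}oxan-4-ylium, chain-bearing carbon configured as in 6 (formed in the flask, not isolated) | [CH+]1C[C@H](CCc2ccc(OCc3ccccc3)c(OC)c2)O[C@H](c2ccc(OCc3ccccc3)c(OC)c2)C1 | intermediate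
11 | (2S,4R,6S)-2-[4-(benzyloxy)-3-methoxyphenyl]-6-{2-[4-(benzyloxy)-3-methoxyphenyl]ethyl}oxan-4-yl acetate (all-cis) | CC(=O)O[C@@H]1C[C@H](CCc2ccc(OCc3ccccc3)c(OC)c2)O[C@H](c2ccc(OCc3ccccc3)c(OC)c2)C1 | intermediate
12 | (2S,4R,6S)-2-(4-hydroxy-3-methoxyphenyl)-6-[2-(4-hydroxy-3-methoxyphenyl)ethyl]oxan-4-yl acetate (formed in the flask, not isolated) | CC(=O)O[C@@H]1C[C@H](CCc2ccc(O)c(OC)c2)O[C@H](c2ccc(O)c(OC)c2)C1 | intermediate
13 | (3S,5S)-5-hydroxy-1,7-bis(4-hydroxy-3-methoxyphenyl)heptan-3-yl acetate | COc1cc(CC[C@H](O)C[C@H](CCc2ccc(O)c(OC)c2)OC(C)=O)ccc1O | target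

**Totals**
Total steps: 5. Longest linear sequence: 5 steps (1 → 3 → 4 → 6 → 11 → 13).

**Steps most likely to fail**

Step 4 (Prins cyclisation). What may go wrong: exchange of the two side chains and erosion of enantiopurity through 2-oxonia-Cope equilibration and aldehyde exchange; sluggish ionisation of the hemiacetal of the electron-rich aldehyde; capture of the C3 cation by fluoride; Lewis-acid loss of a benzyl ether. Fallback, from 6 back to 11: the oxocarbenium ion would be made from a preformed mixed acetal, so that no free aldehyde or water is present. Alcohol 6 is esterified with purchased 4-(benzyloxy)-3-methoxybenzoic acid (DCC, DMAP, CH2Cl2) to (3S)-1-[4-(benzyloxy)-3-methoxyphenyl]hex-5-en-3-yl 4-(benzyloxy)-3-methoxybenzoate F1. The ester is reduced with i-Bu2AlH at −78 °C and the aluminium hemiacetal is acetylated in the same flask (Ac2O, pyridine, DMAP) to the α-acetoxy ether [4-(benzyloxy)-3-methoxyphenyl]{[(3S)-1-[4-(benzyloxy)-3-methoxyphenyl]hex-5-en-3-yl]oxy}methyl acetate F2, used crude as both epimers at the acetal carbon. Ionisation of F2 with BF3·OEt2 and AcOH in CH2Cl2–hexane at 0 °C should give ion 9 directly and close the same ring to 11.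

Step 5 (hydrogenolytic ring opening). What may go wrong: the reaction stalls after O-debenzylation, with the ring C1–O bond left intact, or forcing conditions begin to reduce the arenes. Fallback, from 11 back to 13: the ring would be opened by ionic hydrogenation instead of on the metal surface. Et3SiH and CF3CO2H in CH2Cl2 at −20 → 0 °C ionise the para-alkoxybenzylic C1–O bond and trap the cation with hydride, giving (3S,5S)-1,7-bis[4-(benzyloxy)-3-methoxyphenyl]-5-hydroxyheptan-3-yl acetate F3 after a mild NaHCO3/MeOH wash that removes any trifluoroacetate. Plain hydrogenolysis of the two benzyl ethers (H2, Pd on carbon, EtOAc, rt) then gives 13. Partial loss of benzyl groups in the acid step would be harmless, and acetyl migration is degenerate.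

Step 3 (asymmetric allylation). What may go wrong: incomplete facial selectivity in the allyl transfer, which cannot be corrected later because every following centre is set relative to C5. Fallback, from 4 back to 6: the stereocentre would be secured by resolution and the allyl unit completed by epoxide opening. Aldehyde 4 is methylenated with trimethylsulfonium iodide and KOtBu in DMSO–THF (Corey–Chaykovsky) to racemic 2-{2-[4-(benzyloxy)-3-methoxyphenyl]ethyl}oxirane F4. Hydrolytic kinetic resolution follows with (S,S)-(salen)Co(OAc) (acetate of trivalent cobalt; salen = N,N'-bis(3,5-di-tert-butylsalicylidene)cyclohexane-1,2-diamine) and 0.55 equiv of water. This is the catalyst enantiomer that by the usual correlation for alkyl-substituted terminal epoxides hydrolyses the R epoxide. It should leave (2S)-2-{2-[4-(benzyloxy)-3-methoxyphenyl]ethyl}oxirane F5, and the R enantiomer is removed as (2R)-4-[4-(benzyloxy)-3-methoxyphenyl]butane-1,2-diol F6. Opening of F5 at its terminal carbon with vinylmagnesium bromide and catalytic CuI in THF at −40 °C breaks no bond to the stereocentre and gives 6.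

**Further compounds**
F1 | step 4 | (3S)-1-[4-(benzyloxy)-3-methoxyphenyl]hex-5-en-3-yl 4-(benzyloxy)-3-methoxybenzoate | C=CC[C@H](CCc1ccc(OCc2ccccc2)c(OC)c1)OC(=O)c1ccc(OCc2ccccc2)c(OC)c1
F2 | step 4 | [4-(benzyloxy)-3-methoxyphenyl]{[(3S)-1-[4-(benzyloxy)-3-methoxyphenyl]hex-5-en-3-yl]oxy}methyl acetate (both epimers at the acetal carbon) | C=CC[C@H](CCc1ccc(OCc2ccccc2)c(OC)c1)OC(OC(C)=O)c1ccc(OCc2ccccc2)c(OC)c1
F3 | step 5 | (3S,5S)-1,7-bis[4-(benzyloxy)-3-methoxyphenyl]-5-hydroxyheptan-3-yl acetate | COc1cc(CC[C@H](O)C[C@H](CCc2ccc(OCc3ccccc3)c(OC)c2)OC(C)=O)ccc1OCc1ccccc1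
F4 | step 3 | racemic 2-{2-[4-(benzyloxy)-3-methoxyphenyl]ethyl}oxirane | COc1cc(CCC2CO2)ccc1OCc1ccccc1
F5 | step 3 | (2S)-2-{2-[4-(benzyloxy)-3-methoxyphenyl]ethyl}oxirane | COc1cc(CC[C@H]2CO2)ccc1OCc1ccccc1
F6 | step 3 | (2R)-4-[4-(benzyloxy)-3-methoxyphenyl]butane-1,2-diol | COc1cc(CC[C@@H](O)CO)ccc1OCc1ccccc1
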